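**Plan**

- Retrosynthesis: cut C1–O7 and C2–Br of the oxabicycle (bromoetherification of a cyclohexenol), then C4–O7 with re-formation of a cyclopropane ring-fusion bond (1-substituted 4-methylidenebicyclo[3.1.0]hexane), then the exocyclic methylene, the cyclopropane CH2, the cyclopentenone C–C bonds (aldol, Stetter), and finally the C2′–C3′ bond and C–Br of the bromocyclohexane (bromonium cyclisation).
- Forward ring order: bromocyclohexane (step 2), cyclopentenone (step 7), cyclopropane (step 9), cyclohexene by ring expansion (step 12), 7-oxabicyclo[2.2.1]heptane (step 13).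
- Enabling feature: with oxabicycle locants C1(Me), C2(Br), C3, C4, C5, C6, O7, the oxygen-bearing bridgehead C4 is quaternary and chiral only because bromine sits on C2 and not on C6. It is mapped onto the quaternary cyclopropane carbon C1 of the bicyclo[3.1.0]hexane 17 and carried over with inversion.
- Stereochemistry: C4′–Br from catalyst-controlled bromenium transfer; C1′ by equilibration and separation at enone 12; the cyclopropane from CBS reduction plus hydroxyl-directed Simmons–Smith; the C4 carbinol by invertive water capture; C1/C2 by anti bromoetherification.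

Key step: step 12

Remark 1: primed locants refer to the bromocyclohexane ring. C1′ is exchangeable (α to C=O in 8 and 10, γ in 12) until step 7. An axial bromine next to the gem-dimethyl carbon costs little, so only a modest preference for the diequatorial isomer is assumed and the epimers are separated at 12.
Remark 2: the antipode of the step 2 catalyst is the one that delivers the 4S bromide.
Remark 3: numbered building blocks stand under Reactants and, where they donate atoms, again with SMILES on the reagent line.

**Route**

Step 1
Reactants: 1 6-methylhept-5-en-2-one (sulcatone)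
Product: 3 6-methylhepta-1,5-dien-2-yl acetate, via lithium 6-methylhepta-1,5-dien-2-olate 2 (not isolated)
Conditions: LDA, THF, −78 °C; then Ac2O, −78 → 0 °C
Reagents that add atoms: acetic anhydride, CC(=O)OC(C)=O
Why: Kinetic deprotonation of the methyl ketone at CH3 and O-acetylation of the lithium enolate (enolate trapping) should give the terminal enol acetate; no stereocentre is formed.

Step 2
Reactants: 3 6-methylhepta-1,5-dien-2-yl acetate
Product: 4 (4S)-4-bromo-3,3-dimethylcyclohexan-1-one
Conditions: DBDMH (1.1 equiv), BINOL-derived chiral thiophosphoramide (10 mol%), toluene/CH2Cl2, −78 °C; aq. NaHCO3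
Reagents that add atoms: 1,3-dibromo-5,5-dimethylhydantoin, CC1(C)N(Br)C(=O)N(Br)C1=O
Why: Proposed new method: a chiral Lewis-base–bromenium complex should transfer Br+ face-selectively to the more electron-rich trisubstituted alkene (the enol ester is the poorer π-donor, whereas an allylsilane terminus would be brominated first), the bromonium ion is opened at its tertiary carbon by the enol-acetate CH2 through a chair-like six-membered transition state that places bromine equatorial, and the acyloxycarbenium ion sheds acetyl to give the ketone with C4 (S) set by the catalyst, the closest known reaction type being catalytic enantioselective bromonium-induced polyene cyclisation of arene-terminated geranyl and homogeranyl substrates combined with enol-ester termination of cation–olefin cyclisations.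

Step 3
Reactants: 4 (4S)-4-bromo-3,3-dimethylcyclohexan-1-one
Product: 5 (1S)-1-bromo-2,2-dimethyl-4-methylidenecyclohexane
Conditions: Zn, CH2Br2, TiCl4, THF/CH2Cl2, 0 °C → rt
Reagents that add atoms: dibromomethane, BrCBr
Why: Takai–Lombardo methylenation is a non-basic titanium–zinc methylene transfer, so the ketone should become the exocyclic alkene without an enolate that could displace the γ-bromide (1,3-elimination to a bicyclo[3.1.0]hexanone); the stereocentre is untouched.

Step 4
Reactants: 5 (1S)-1-bromo-2,2-dimethyl-4-methylidenecyclohexane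
Product: 7 [(4S)-4-bromo-3,3-dimethylcyclohexyl]methanol (C1 epimer mixture), via B-alkyl-9-borabicyclononane 6 (not isolated)
Conditions: 9-BBN, THF, 0 °C → rt; then H2O2, aq. NaOAc, 0 °C → rt
Reagents that add atoms: hydrogen peroxide, OO
Why: Anti-Markovnikov hydroboration–oxidation places boron and then hydroxyl on the exocyclic carbon; the new C1 centre forms unselectively, which is immaterial because it is equilibrated in step 7.

Step 5
Reactants: 7 [(4S)-4-bromo-3,3-dimethylcyclohexyl]methanol
Product: 8 (4S)-4-bromo-3,3-dimethylcyclohexane-1-carbaldehyde (C1 epimer mixture)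
Conditions: Dess–Martin periodinane, NaHCO3, CH2Cl2, 0 °C → rt
Reagents that add atoms: none
Why: Dess–Martin oxidation of the primary alcohol should stop at the aldehyde under neutral conditions that leave the secondary bromide alone.

Step 6
Reactants: 8 (4S)-4-bromo-3,3-dimethylcyclohexane-1-carbaldehyde; 9 methyl vinyl ketone
Product: 10 1-[(4S)-4-bromo-3,3-dimethylcyclohexyl]pentane-1,4-dione (C1′ epimer mixture)
Conditions: 3-benzyl-5-(2-hydroxyethyl)-4-methylthiazolium chloride (20 mol%), Et3N, EtOH, 75 °C
Reagents that add atoms: methyl vinyl ketone (9), CC(=O)C=C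
Why: Stetter reaction: the thiazolylidene converts the aldehyde into an acyl-anion equivalent (Breslow intermediate) that adds 1,4 to the enone and gives the 1,4-diketone.

Step 7
Reactants: 10 1-[(4S)-4-bromo-3,3-dimethylcyclohexyl]pentane-1,4-dione
Product: 12 3-[(1S,4S)-4-bromo-3,3-dimethylcyclohexyl]cyclopent-2-en-1-one, via 3-hydroxycyclopentanone aldol 11 (not isolated)
Conditions: KOH (0.5 M), MeOH, 20 → 45 °C; SiO2 chromatography; C1′ epimer re-equilibrated (DBU cat., toluene) and recycled
Reagents that add atoms: none
Why: Intramolecular aldol condensation: the methyl-ketone enolate attacks the cyclohexyl ketone and E1cB dehydration gives the conjugated 3-substituted cyclopentenone, while C1′ equilibrates through the enolate of 10 and the dienolate of 12, so the trans (1S,4S) isomer with bromine and ring substituent both equatorial is enriched and then separated from its epimer, which needs an axial bromine (temperature is kept low because that epimer can lose HBr under base).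

Step 8
Reactants: 12 3-[(1S,4S)-4-bromo-3,3-dimethylcyclohexyl]cyclopent-2-en-1-one
Product: 13 (1R)-3-[(1S,4S)-4-bromo-3,3-dimethylcyclohexyl]cyclopent-2-en-1-ol
Conditions: (S)-2-methyl-CBS-oxazaborolidine (20 mol%), BH3·SMe2, THF, −30 °C; MeOH
Reagents that add atoms: none
Why: Corey–Bakshi–Shibata reduction: with the olefinic arm acting as the larger carbonyl substituent, the (S)-oxazaborolidine–borane complex should deliver hydride to the face that gives the 1R allylic alcohol (reagent control; the remote cyclohexane centres exert no bias).

Step 9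
Reactants: 13 (1R)-3-[(1S,4S)-4-bromo-3,3-dimethylcyclohexyl]cyclopent-2-en-1-ol; 14 diiodomethane
Product: 15 (1S,2R,5R)-5-[(1S,4S)-4-bromo-3,3-dimethylcyclohexyl]bicyclo[3.1.0]hexan-2-ol
Conditions: Et2Zn, CH2I2, CH2Cl2, −10 → 20 °C
Reagents that add atoms: diiodomethane (14), ICI
Why: Furukawa-type Simmons–Smith cyclopropanation: the zinc alkoxide of the allylic alcohol delivers methylene to the alkene face syn to oxygen, so the 1R carbinol fixes both cyclopropane centres (1S and the quaternary 5R).

Step 10
Reactants: 15 (1S,2R,5R)-5-[(1S,4S)-4-bromo-3,3-dimethylcyclohexyl]bicyclo[3.1.0]hexan-2-ol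
Product: 16 (1S,5R)-5-[(1S,4S)-4-bromo-3,3-dimethylcyclohexyl]bicyclo[3.1.0]hexan-2-one
Conditions: Dess–Martin periodinane, NaHCO3, CH2Cl2, 0 °C → rt
Reagents that add atoms: none
Why: Dess–Martin oxidation gives the cyclopropyl ketone; the carbinol centre has done its work and the cis-fused cyclopropane centres cannot epimerise.

Step 11
Reactants: 16 (1S,5R)-5-[(1S,4S)-4-bromo-3,3-dimethylcyclohexyl]bicyclo[3.1.0]hexan-2-one
Product: 17 (1R,5R)-1-[(1S,4S)-4-bromo-3,3-dimethylcyclohexyl]-4-methylidenebicyclo[3.1.0]hexane
Conditions: Ph3PCH3Br, KOt-Bu, THF, 0 °C → rt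
Reagents that add atoms: methyltriphenylphosphonium bromide, C[P+](c1ccccc1)(c1ccccc1)c1ccccc1.[Br-]
Why: Wittig methylenation of the unhindered ring ketone installs the exocyclic alkene next to the cyclopropane; the equatorially locked bromide has no anti-periplanar hydrogen and should survive the ylide.

Step 12
Reactants: 17 (1R,5R)-1-[(1S,4S)-4-bromo-3,3-dimethylcyclohexyl]-4-methylidenebicyclo[3.1.0]hexane
Product: 18 (1S)-1-[(1S,4S)-4-bromo-3,3-dimethylcyclohexyl]-4-methylcyclohex-3-en-1-ol
Conditions: aq. HClO4 (0.05 M), acetone/H2O 2:1, 0 → 20 °C; NaHCO3 quench at full conversion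
Reagents that add atoms: water, O
Why: Protonation of the exocyclic methylene at its CH2 carbon gives a tertiary cyclopropylcarbinyl (bicyclobutonium-type) cation at C4 of the bicyclohexane, and water attacks the quaternary cyclopropane carbon C1 from the side opposite the C1–C5 fusion bond as that bond breaks, forming the C–O bond and the C4=C5 alkene. The closest known reaction is the acid-catalysed hydration of sabinene to terpinen-4-ol, supported by stereoinvertive nucleophilic substitution at the quaternary carbon of cyclopropylcarbinyl cations. No ring is closed by bond formation: the six-membered ring arises by ring expansion, the five-membered ring gaining the former cyclopropane CH2 when the fusion bond is cleaved (cyclopropylcarbinyl–homoallyl rearrangement). The only new stereocentre, the carbinol carbon (1S), is controlled by the (1R,5R) cyclopropane through backside water capture, so the information from steps 8 and 9 is transferred. The step needs cleavage of the fusion bond and not of the external C5–C6 bond, which the substrate secures because only C1 is quaternary and can carry positive charge; it also needs water capture to outrun collapse to a free cyclohexenyl cation or proton loss to dienes, which a water-rich medium, a non-nucleophilic counter-ion and low temperature should favour.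

Step 13
Reactants: 18 (1S)-1-[(1S,4S)-4-bromo-3,3-dimethylcyclohexyl]-4-methylcyclohex-3-en-1-ol
Product: 19 (1R,2R,4S)-2-bromo-4-[(1S,4S)-4-bromo-3,3-dimethylcyclohexyl]-1-methyl-7-oxabicyclo[2.2.1]heptane
Conditions: NBS, CH2Cl2, 0 °C
Reagents that add atoms: N-bromosuccinimide, O=C1CCC(=O)N1Br
Why: Bromoetherification: the bromonium ion on the alkene face remote from the hydroxyl is opened by the tertiary alcohol at the more substituted carbon across the boat (5-exo), which closes the 7-oxabicyclo[2.2.1]heptane and leaves bromine on C2 anti to the oxygen bridge, so C1 (R) and C2 (R) follow from the C4 carbinol configuration.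

**Compound list**

1 | 6-methylhept-5-en-2-one (sulcatone) | CC(C)=CCCC(C)=O | starting material
2 | lithium 6-methylhepta-1,5-dien-2-olate | C=C([O-])CCC=C(C)C.[Li+] | intermediate (not isolated)
3 | 6-methylhepta-1,5-dien-2-yl acetate | CC(=O)OC(=C)CCC=C(C)C | intermediate
4 | (4S)-4-bromo-3,3-dimethylcyclohexan-1-one | CC1(C)CC(=O)CC[C@@H]1Br | intermediate
5 | (1S)-1-bromo-2,2-dimethyl-4-methylidenecyclohexane | CC1(C)CC(=C)CC[C@@H]1Br | intermediate
6 | 9-{[(4S)-4-bromo-3,3-dimethylcyclohexyl]methyl}-9-borabicyclo[3.3.1]nonane (C1 epimers) | CC1(C)CC(CB2C3CCCC2CCC3)CC[C@@H]1Br | intermediate (not isolated)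
7 | [(4S)-4-bromo-3,3-dimethylcyclohexyl]methanol (C1 epimers) | CC1(C)CC(CO)CC[C@@H]1Br | intermediate
8 | (4S)-4-bromo-3,3-dimethylcyclohexane-1-carbaldehyde (C1 epimers) | CC1(C)CC(C=O)CC[C@@H]1Br | intermediate
9 | methyl vinyl ketone | CC(=O)C=C | starting material
10 | 1-[(4S)-4-bromo-3,3-dimethylcyclohexyl]pentane-1,4-dione (C1′ epimers) | CC1(C)CC(C(=O)CCC(C)=O)CC[C@@H]1Br | intermediate
11 | 3-[(4S)-4-bromo-3,3-dimethylcyclohexyl]-3-hydroxycyclopentan-1-one (stereoisomer mixture) | CC1(C)CC(C2(O)CCC(=O)C2)CC[C@@H]1Br | intermediate (not isolated)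
12 | 3-[(1S,4S)-4-bromo-3,3-dimethylcyclohexyl]cyclopent-2-en-1-one | CC1(C)C[C@@H](C2=CC(=O)CC2)CC[C@@H]1Br | intermediate
13 | (1R)-3-[(1S,4S)-4-bromo-3,3-dimethylcyclohexyl]cyclopent-2-en-1-ol | CC1(C)C[C@@H](C2=C[C@H](O)CC2)CC[C@@H]1Br | intermediate
14 | diiodomethane | ICI | starting material
15 | (1S,2R,5R)-5-[(1S,4S)-4-bromo-3,3-dimethylcyclohexyl]bicyclo[3.1.0]hexan-2-ol (OH cis to the cyclopropane CH2) | CC1(C)C[C@@H]([C@@]23C[C@@H]2[C@H](O)CC3)CC[C@@H]1Br | intermediate
16 | (1S,5R)-5-[(1S,4S)-4-bromo-3,3-dimethylcyclohexyl]bicyclo[3.1.0]hexan-2-one | CC1(C)C[C@@H]([C@@]23C[C@@H]2C(=O)CC3)CC[C@@H]1Br | intermediate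
17 | (1R,5R)-1-[(1S,4S)-4-bromo-3,3-dimethylcyclohexyl]-4-methylidenebicyclo[3.1.0]hexane | CC1(C)C[C@@H]([C@@]23C[C@@H]2C(=C)CC3)CC[C@@H]1Br | intermediate
18 | (1S)-1-[(1S,4S)-4-bromo-3,3-dimethylcyclohexyl]-4-methylcyclohex-3-en-1-ol | CC1(C)C[C@@H]([C@]2(O)CCC(C)=CC2)CC[C@@H]1Br | intermediate
19 | (1R,2R,4S)-2-bromo-4-[(1S,4S)-4-bromo-3,3-dimethylcyclohexyl]-1-methyl-7-oxabicyclo[2.2.1]heptane (C2–Br anti to O7) | CC1(C)C[C@@H]([C@@]23CC[C@@](C)(O2)[C@H](Br)C3)CC[C@@H]1Br | target

Total step count: 13. Longest linear sequence: 13.

**Steps most likely to fail**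

Step 2 (labelled step). The catalyst may discriminate the alkene faces poorly, since the substrate has no aryl group for recognition, or bromenium may be transferred to the enol ester instead of the prenyl alkene. The fallback uses known chemistry and replaces catalyst control by resolution. It sets out from 3: cyclisation with 2,4,4,6-tetrabromocyclohexa-2,5-dien-1-one in MeNO2/CH2Cl2 at 0 °C should give racemic 4-bromo-3,3-dimethylcyclohexan-1-one F1. Acid-catalysed ketalisation with (R,R)-hydrobenzoin then gives two diastereomeric spiro-ketals, from which (2R,3R,8S)-8-bromo-7,7-dimethyl-2,3-diphenyl-1,4-dioxaspiro[4.5]decane F2 is isolated by crystallisation or chromatography. Mild aqueous acid hydrolysis of F2 comes back to the route at 4.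

Step 12. Stereochemical information may be lost if the cation relaxes to a free cyclohexenyl cation before water arrives, and proton loss to dienes may compete. The fallback builds the carbinol by reagent-controlled ketone allylation and the ring by metathesis. It sets out from 8: addition of 3-methylbut-3-en-1-ylmagnesium bromide gives 1-[(4S)-4-bromo-3,3-dimethylcyclohexyl]-4-methylpent-4-en-1-ol F3. Dess–Martin oxidation, followed by base equilibration and separation as in step 7, gives 1-[(1S,4S)-4-bromo-3,3-dimethylcyclohexyl]-4-methylpent-4-en-1-one F4. Catalytic asymmetric allylboration (allylboronic acid pinacol ester, chiral 3,3′-disubstituted BINOL catalyst), which relies on the size difference between the cyclohexyl group and the primary chain, gives (4S)-4-[(1S,4S)-4-bromo-3,3-dimethylcyclohexyl]-7-methylocta-1,7-dien-4-ol F5. Ring-closing metathesis with a second-generation ruthenium benzylidene–NHC catalyst comes back to the route at 18.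

Step 7. The thermodynamic bias at C1′ may be too small and the two epimers may co-elute; slow dehydrobromination of the axial-bromide epimer may also erode material. The fallback replaces physical separation by kinetic chemical differentiation. It sets out from 10: the aldol condensation is run as before and 12 is carried on together with its epimer 3-[(1R,4S)-4-bromo-3,3-dimethylcyclohexyl]cyclopent-2-en-1-one F6. Reduction under the step 8 conditions gives 13 together with (1R)-3-[(1R,4S)-4-bromo-3,3-dimethylcyclohexyl]cyclopent-2-en-1-ol F7. Treatment with KOt-Bu in DMSO at rt should remove HBr only from F7, whose chair can place bromine axial and anti to H-5′, giving (1R)-3-[(1R)-5,5-dimethylcyclohex-3-en-1-yl]cyclopent-2-en-1-ol F8. In 13 an axial bromine would force the cyclopentenyl group against the axial methyl group, so it should survive; chromatographic removal of F8 comes back to the route at 13.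

**Further compounds**

F1 | step 2 | racemic 4-bromo-3,3-dimethylcyclohexan-1-one | CC1(C)CC(=O)CCC1Br
F2 | step 2 | (2R,3R,8S)-8-bromo-7,7-dimethyl-2,3-diphenyl-1,4-dioxaspiro[4.5]decane | CC1(C)CC2(CC[C@@H]1Br)O[C@H](c1ccccc1)[C@@H](c1ccccc1)O2
F3 | step 12 | 1-[(4S)-4-bromo-3,3-dimethylcyclohexyl]-4-methylpent-4-en-1-ol (stereoisomer mixture) | CC1(C)CC(C(O)CCC(C)=C)CC[C@@H]1Br
F4 | step 12 | 1-[(1S,4S)-4-bromo-3,3-dimethylcyclohexyl]-4-methylpent-4-en-1-one | CC1(C)C[C@@H](C(=O)CCC(C)=C)CC[C@@H]1Br
F5 | step 12 | (4S)-4-[(1S,4S)-4-bromo-3,3-dimethylcyclohexyl]-7-methylocta-1,7-dien-4-ol | CC1(C)C[C@@H]([C@@](O)(CC=C)CCC(C)=C)CC[C@@H]1Br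
F6 | step 7 | 3-[(1R,4S)-4-bromo-3,3-dimethylcyclohexyl]cyclopent-2-en-1-one | CC1(C)C[C@H](C2=CC(=O)CC2)CC[C@@H]1Br
F7 | step 7 | (1R)-3-[(1R,4S)-4-bromo-3,3-dimethylcyclohexyl]cyclopent-2-en-1-ol | CC1(C)C[C@H](C2=C[C@H](O)CC2)CC[C@@H]1Br
F8 | step 7 | (1R)-3-[(1R)-5,5-dimethylcyclohex-3-en-1-yl]cyclopent-2-en-1-ol | CC1(C)C[C@H](C2=C[C@H](O)CC2)CC=C1
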